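**Strategy.** With the quinone ring numbered C1 (the carbonyl between the methoxy-bearing C2 and the side-chain-bearing C6) through C6, the ring is read as a masked 5-substituted cyclohexane-1,3-dione: C2 and C4 carry oxygen 1,3 to each other across C3–H, and C6 lies β to C4. A Michael–Claisen annulation therefore joins an acyclic (R)-δ-hydroxy enone (C3–C4(=O)–C5=C6 plus side chain) with dimethyl malonate (C1–C2), forming C1–C6 and C2–C3 in one operation; decarboxylation removes the activating ester and every new stereocentre. Iodine–methanol aromatisation, Teuber oxidation (oxygen onto C1) and acetylation finish the route. The carbinol centre comes from a Keck allylation.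

Key step: step 3

Remark: the carbinol carbon of the target is read from the SMILES as (R) (O > CH2–quinone > tridecyl > H).

**Step 1**
Reactants: 1 tetradecanal; 2 allyltributylstannane
Product: 4 (4R)-heptadec-1-en-4-ol, via tributylstannyl ether 3 (not isolated)
Conditions: (S)-BINOL (20 mol%), Ti(OiPr)4 (10 mol%), 4 Å MS, CH2Cl2, −20 °C; aq. NaHCO3
Reagents that add atoms: none
Why: Keck asymmetric allylation, in which the Lewis acid formed from (S)-BINOL and Ti(OiPr)4 activates the aldehyde and exposes its Si face to the allylstannane, which for an unbranched aliphatic aldehyde should set the new carbinol centre as (R); tin ether 3 is hydrolysed on work-up.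

**Step 2**
Reactants: 4 (4R)-heptadec-1-en-4-ol; 5 but-3-en-2-one (4 equiv)
Product: 6 (3E,6R)-6-hydroxynonadec-3-en-2-one
Conditions: second-generation Hoveyda–Grubbs catalyst (3 mol%), CH2Cl2, 40 °C
Reagents that add atoms: none
Why: Olefin cross-metathesis of a terminal homoallylic alkene with an electron-poor enone that homodimerises slowly should give the (E)-cross product selectively, and the ruthenium carbene leaves the free hydroxyl and the carbinol centre untouched.

**Step 3**
Reactants: 6 (3E,6R)-6-hydroxynonadec-3-en-2-one; 7 dimethyl malonate (1.2 equiv)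
Product: 11 5-[(2R)-2-hydroxypentadecyl]cyclohexane-1,3-dione, via Michael adduct 8 (not isolated), via cyclic keto ester 9 (not isolated), via keto acid 10 (not isolated)
Conditions: NaOMe (1.3 equiv), MeOH, 0 °C to reflux; then 2 M NaOH, reflux; then HCl to pH 2, 70 °C
Reagents that add atoms: none
Why: The malonate anion adds 1,4 to the enone (new bond from the malonate carbon to the β-carbon, the future ring carbon bearing the side chain), the methyl ketone of 8 is enolised at CH3 and that enolate attacks one malonate ester (new bond from the former methyl carbon to the ester carbon) to give the stabilised enolate of 9, after which hydroxide cleaves the remaining ester and acidification decarboxylates β-keto acid 10. The closest known reaction type is the Michael–Claisen (Dieckmann) annulation of enones with malonates used for dimedone and 5-alkylresorcinol precursors. The carbocycle closes by a 6-(enolendo)-exo-trig acyl substitution, the only productive mode because closure through the internal CH2 enolate would give a four-membered ring. The two ring stereocentres created in 8 and 9 form as mixtures and need no control, since one is lost with CO2 and the other becomes non-stereogenic in the locally symmetric dione, so all isomers should converge on a single 11 whose only stereocentre is the untouched (R)-carbinol. The step needs 1,4- over 1,2-addition, which the soft, doubly stabilised nucleophile under reversible conditions secures, and tolerance of the free δ-hydroxyl, which as an alkoxide is a poor leaving group and can at most lactonise reversibly onto an ester that hydroxide reopens.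

**Step 4**
Reactants: 11 5-[(2R)-2-hydroxypentadecyl]cyclohexane-1,3-dione
Product: 13 3-[(2R)-2-hydroxypentadecyl]-5-methoxyphenol, via methyl enol ether 12 (not isolated)
Conditions: I2 (1.2 equiv), MeOH, reflux; aq. Na2S2O3
Reagents that add atoms: methanol CO
Why: Iodine–methanol aromatisation of a cyclohexane-1,3-dione, in which acid formed in the flask gives vinylogous ester 12 and iodination of its dienol at a ring CH2 followed by loss of HI and tautomerisation gives the phenol; the two carbonyl carbons of 11 are constitutionally equivalent, so either mode of enol ether formation leads to the same 13, and the vinylogous ester carbonyl should resist a second methylation.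

**Step 5**
Reactants: 13 3-[(2R)-2-hydroxypentadecyl]-5-methoxyphenol
Product: 14 2-[(2R)-2-hydroxypentadecyl]-6-methoxycyclohexa-2,5-diene-1,4-dione
Conditions: K2NO(SO3)2 (2.5 equiv), KH2PO4 (aq.), acetone, rt
Reagents that add atoms: potassium nitrosodisulfonate (Fremy's salt) [K+].[K+].[O]N(S(=O)(=O)[O-])S(=O)(=O)[O-]
Why: Teuber oxidation, in which the nitroxyl radical abstracts the phenolic hydrogen and a second equivalent couples at the free para position (the ring CH between the methoxy- and alkyl-bearing carbons) before collapse to the para-quinone, the secondary alcohol being inert to this one-electron oxidant.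

**Step 6**
Reactants: 14 2-[(2R)-2-hydroxypentadecyl]-6-methoxycyclohexa-2,5-diene-1,4-dione
Product: 15 target
Conditions: Ac2O (1.5 equiv), pyridine, CH2Cl2, 0 °C to rt
Reagents that add atoms: acetic anhydride CC(=O)OC(C)=O
Why: Pyridine-mediated O-acetylation (nucleophilic acyl substitution) at the only hydroxyl breaks no bond to the stereocentre, so the (R)-configuration should be retained.

**Compound list**

1 | tetradecanal | CCCCCCCCCCCCCC=O | starting material
2 | allyltributylstannane | C=CC[Sn](CCCC)(CCCC)CCCC | starting material
3 | tributyl{[(4R)-heptadec-1-en-4-yl]oxy}stannane | CCCCCCCCCCCCC[C@H](CC=C)O[Sn](CCCC)(CCCC)CCCC | intermediate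
4 | (4R)-heptadec-1-en-4-ol | CCCCCCCCCCCCC[C@H](CC=C)O | intermediate
5 | but-3-en-2-one (methyl vinyl ketone) | CC(=O)C=C | starting material
6 | (3E,6R)-6-hydroxynonadec-3-en-2-one | CCCCCCCCCCCCC[C@H](C/C=C/C(C)=O)O | intermediate
7 | dimethyl malonate | COC(=O)CC(=O)OC | starting material
8 | dimethyl 2-[(6R)-6-hydroxy-2-oxononadecan-4-yl]propanedioate (mixture at C4) | CCCCCCCCCCCCC[C@H](CC(CC(C)=O)C(C(=O)OC)C(=O)OC)O | intermediate
9 | methyl 2-hydroxy-6-[(2R)-2-hydroxypentadecyl]-4-oxocyclohex-2-ene-1-carboxylate (isomer mixture, present as its sodium enolate) | CCCCCCCCCCCCC[C@H](CC1CC(=O)C=C(O)C1C(=O)OC)O | intermediate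
10 | 2-hydroxy-6-[(2R)-2-hydroxypentadecyl]-4-oxocyclohex-2-ene-1-carboxylic acid (isomer mixture) | CCCCCCCCCCCCC[C@H](CC1CC(=O)C=C(O)C1C(O)=O)O | intermediate
11 | 5-[(2R)-2-hydroxypentadecyl]cyclohexane-1,3-dione | CCCCCCCCCCCCC[C@H](CC1CC(=O)CC(=O)C1)O | intermediate
12 | 5-[(2R)-2-hydroxypentadecyl]-3-methoxycyclohex-2-en-1-one (mixture at C5) | CCCCCCCCCCCCC[C@H](CC1CC(=O)C=C(OC)C1)O | intermediate
13 | 3-[(2R)-2-hydroxypentadecyl]-5-methoxyphenol | CCCCCCCCCCCCC[C@H](Cc1cc(O)cc(OC)c1)O | intermediate
14 | 2-[(2R)-2-hydroxypentadecyl]-6-methoxycyclohexa-2,5-diene-1,4-dione | CCCCCCCCCCCCC[C@H](CC1=CC(=O)C=C(OC)C1=O)O | intermediate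
15 | (2R)-1-(5-methoxy-3,6-dioxocyclohexa-1,4-dien-1-yl)pentadecan-2-yl acetate | CCCCCCCCCCCCC[C@H](CC1=CC(=O)C=C(OC)C1=O)OC(C)=O | target

**Total step count:** 6. **Longest linear sequence:** 6 steps (fully linear from 1).

**Steps most likely to fail**

Step 3. The free δ-hydroxyl may interfere: the alkoxide of 6 could fragment by a retro-vinylogous aldol before the Michael addition, or relactonisation of the hydroxy acid could slow the decarboxylation. The fallback sets out from 4 and masks the hydroxyl. Silylation (TBSCl, imidazole, DMF) would give (4R)-tert-butyl(heptadec-1-en-4-yloxy)dimethylsilane F1, and cross-metathesis with 5 would give (3E,6R)-6-[(tert-butyldimethylsilyl)oxy]nonadec-3-en-2-one F2. The annulation with 7 is then run in stages through the silylated Michael adduct F3, the silylated cyclic keto ester F4, the silylated keto acid F5 and the silylated dione F6. Warm aqueous HCl finally removes the silyl ether, and the fallback comes back to the route at 11.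

Step 4. Methylation of the second carbonyl may compete with aromatisation, giving mixtures of mono- and dimethyl ether, and reversible iodination at the CH2 between the carbonyls may slow the dehydrogenation. The fallback sets out from 11 and drives the reaction deliberately to the diether (I2, HC(OMe)3, MeOH, prolonged reflux), giving (2R)-1-(3,5-dimethoxyphenyl)pentadecan-2-ol F7. One methyl ether is then cleaved with NaSEt in DMF at 140 °C; the phenoxide formed resists a second cleavage. The fallback comes back at 13.

Step 6. The electron-poor methoxyquinone may suffer conjugate addition or base-induced decomposition during acylation, and the hydroxy quinone 14 itself may prove labile on handling. The fallback sets out from 13 and installs the acetate before the oxidation. Peracetylation (Ac2O, pyridine) would give (2R)-1-(3-acetoxy-5-methoxyphenyl)pentadecan-2-yl acetate F8. The more labile aryl acetate is then cleaved selectively (NH4OAc, aq. MeOH, rt) to (2R)-1-(3-hydroxy-5-methoxyphenyl)pentadecan-2-yl acetate F9. Teuber oxidation of F9 with K2NO(SO3)2 under the buffered conditions of step 5 comes back to the route at 15.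

**Further compounds**

F1 | step 3 | (4R)-tert-butyl(heptadec-1-en-4-yloxy)dimethylsilane | CCCCCCCCCCCCC[C@H](CC=C)O[Si](C)(C)C(C)(C)C
F2 | step 3 | (3E,6R)-6-[(tert-butyldimethylsilyl)oxy]nonadec-3-en-2-one | CCCCCCCCCCCCC[C@H](C/C=C/C(C)=O)O[Si](C)(C)C(C)(C)C
F3 | step 3 | dimethyl 2-{(6R)-6-[(tert-butyldimethylsilyl)oxy]-2-oxononadecan-4-yl}propanedioate | CCCCCCCCCCCCC[C@H](CC(CC(C)=O)C(C(=O)OC)C(=O)OC)O[Si](C)(C)C(C)(C)C
F4 | step 3 | methyl 6-{(2R)-2-[(tert-butyldimethylsilyl)oxy]pentadecyl}-2-hydroxy-4-oxocyclohex-2-ene-1-carboxylate | CCCCCCCCCCCCC[C@H](CC1CC(=O)C=C(O)C1C(=O)OC)O[Si](C)(C)C(C)(C)C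
F5 | step 3 | 6-{(2R)-2-[(tert-butyldimethylsilyl)oxy]pentadecyl}-2-hydroxy-4-oxocyclohex-2-ene-1-carboxylic acid | CCCCCCCCCCCCC[C@H](CC1CC(=O)C=C(O)C1C(O)=O)O[Si](C)(C)C(C)(C)C
F6 | step 3 | 5-{(2R)-2-[(tert-butyldimethylsilyl)oxy]pentadecyl}cyclohexane-1,3-dione | CCCCCCCCCCCCC[C@H](CC1CC(=O)CC(=O)C1)O[Si](C)(C)C(C)(C)C
F7 | step 4 | (2R)-1-(3,5-dimethoxyphenyl)pentadecan-2-ol | CCCCCCCCCCCCC[C@H](Cc1cc(OC)cc(OC)c1)O
F8 | step 6 | (2R)-1-(3-acetoxy-5-methoxyphenyl)pentadecan-2-yl acetate | CCCCCCCCCCCCC[C@H](Cc1cc(OC(C)=O)cc(OC)c1)OC(C)=O
F9 | step 6 | (2R)-1-(3-hydroxy-5-methoxyphenyl)pentadecan-2-yl acetate | CCCCCCCCCCCCC[C@H](Cc1cc(O)cc(OC)c1)OC(C)=O
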